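Late in the eta run, between 46 min and 66 min, the second-order constant, reckoned from the mean [product] of that interval, reads 0.0387 M⁻¹ min⁻¹, lower than the 0.0658 M⁻¹ min⁻¹ read over the first 5.0 min of the gamma run.

| setting | gamma | eta | alpha |
|---|---|---|---|
| substrate | 0.150 M | 0.450 M | 0.0750 M |
| reagent | 0.300 M | 0.300 M | 0.150 M |
| time |  |  | 66 min |

| run | time / min | [product] / M |
|---|---|---|
| gamma run | 5.0 | 0.0138 |
| gamma run | 15 | 0.0348 |
| gamma run | 29 | 0.0572 |
| gamma run | 46 | 0.0747 |
| gamma run | 66 | 0.0904 |
| eta run | 5.0 | 0.0384 |
| eta run | 15 | 0.0890 |
| eta run | 29 | 0.1326 |
| eta run | 46 | 0.1654 |
| eta run | 66 | 0.1910 |

(each reading ± 4 × 10⁻⁴ M)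

- Overall: substrate + reagent -> product.
- Constant volume, constant temperature.
- Readings of a species count what is bound in complexes too.
- "The second partner" is reagent.
- An order is taken over about fifteen percent of the charge, up and down.

1. apparent order in [substrate] of the starting rate, round the charge of the gamma run (the rate where two percent of its substrate have turned into product) (one fixed amount of product, the same in the runs compared)
2. product in the alpha run at 66 min, as a share of the substrate charged
3. which of these the readings show (the by-product binds the second partner / the second partner is lost in pairs / two substrates go astray together)

1. Were the slowing tied to the clock, gamma and eta would read alike over the same interval. Gamma reads 0.0535 M⁻¹ min⁻¹, higher than eta, and eta holds the higher mean [product], 0.178 M. So the reckoning follows [product].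

2. A straight line for the inverse constant against [product], through the early gamma reading at 6.90 mM and the late eta reading, gives the brake amount B, the [product] at which the apparent constant has fallen to 0.5 of its start value: 0.237 M. The start constant is 0.0677 M⁻¹ min⁻¹. The constant is divided by one plus [product]/B, the divisor.

3. For the constant to fall that far in alpha, [product] must reach B. But substrate, the limiting reagent there, is charged at 0.0750 M, less than B. My reckoning: without a brake, alpha reaches 0.0333 M. The divisor at half that product is 1.07, which lowers the yield to 0.0318 M, or 42.4%.

4. At one fixed [product] the divisor is the same in gamma and eta, so the rate follows [substrate], with an order near one.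

5. The forecast gives 1.02, 42% and "the by-product binds the second partner", on the ground that “Interval k values from both runs fall on one curve against product, not time”.

The flask gives 1.0, 41.7% and "the by-product binds the second partner".

    substrate + reagent → product + by-product (0.06540 M⁻¹ min⁻¹)
    reagent + by-product ⇌ reagent-by-product salt, settled at all times (5.290 M⁻¹)

Throughout the 66 min of the alpha run, substrate and reagent made product and by-product, while by-product and reagent stood at equilibrium with the reagent-by-product salt. At 66 min alpha holds 0.0313 M of product, which puts the divisor from B at 1.13. The eta run reaches half of its substrate charge at 111 min, where the divisor from B stands at 1.95.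

(The data are calculated with made-up constants.)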